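## Retrosynthetic overview

1. Target ⇐ fluoride desilylation and hydride reduction of a trans-1-aryl-1,2-dihydronaphthalene carrying a C3 methyl ester and a C2 acyl-oxazolidinone.
2. That dihydronaphthalene ⇐ intramolecular Friedel–Crafts closure (C1–C8a) of a benzylic alcohol, setting C1 trans to C2. This carbocycle is the only ring built and it is formed last; both arene rings are bought.
3. The benzylic alcohol ⇐ Evans boron aldol (C1–C2 bond, sets C2) joining TIPS-vanillin with an (E)-arylidene-succinyl oxazolidinone.
4. The imide half ⇐ Heck reaction of TIPS-protected 4-bromoguaiacol (from catechol) with an itaconyl oxazolidinone (from itaconic anhydride).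
5. The aldehyde half ⇐ p-cresol by benzylic oxidation, bromination, Cu-mediated methoxylation and silylation.

Assumption: (S)-4-benzyl-2-oxazolidinone is treated as a recoverable chiral auxiliary (a reagent), since none of its atoms reach the target. Locants follow the target drawn as a 1-aryl-1,2-dihydronaphthalene (C1 = ArCH, C2 = CH–CH2OH, C3 = C–CH2OH, C4 = =CH). The target is (1S,2R), trans.

## Route

**Step 1**
Reactants: 1, catechol
Product: 2, 2-methoxyphenol (guaiacol)
Conditions: MeI (1.0 equiv), K2CO3 (1.0 equiv), acetone, reflux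
Reagents that add atoms: iodomethane, CI
Why: Williamson mono-O-methylation of a symmetric diphenol; over-methylated veratrole is neutral and is removed by base extraction.

**Step 2**
Reactants: 2, guaiacol
Product: 3, 4-bromo-2-methoxyphenol
Conditions: n-Bu4NBr3 (1.0 equiv), CH2Cl2–MeOH, rt
Reagents that add atoms: tetrabutylammonium tribromide (Bu4N+ Br3−, written as the bromide salt with Br2), CCCC[N+](CCCC)(CCCC)CCCC.[Br-].BrBr
Why: Electrophilic aromatic bromination with a mild tribromide source goes para to the free OH, which is a stronger director than OMe.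

**Step 3**
Reactants: 3, 4-bromo-2-methoxyphenol
Product: 4, (4-bromo-2-methoxyphenoxy)triisopropylsilane
Conditions: TIPSCl, imidazole, DMF, rt
Reagents that add atoms: chlorotriisopropylsilane, CC(C)[Si](Cl)(C(C)C)C(C)C
Why: Phenol silylation; the aryl TIPS ether tolerates the later Pd/amine, boron enolate, TFA and LiAlH4 conditions and keeps the ring electron-rich.

**Step 4**
Reactants: 5, itaconic anhydride
Product: 6, (S)-4-(4-benzyl-2-oxooxazolidin-3-yl)-2-methylene-4-oxobutanoic acid
Conditions: (S)-4-benzyl-2-oxazolidinone, n-BuLi, THF, −78 °C; then 5, −78 °C; AcOH quench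
Reagents that add atoms: (S)-4-benzyl-2-oxazolidinone, O=C1N[C@@H](Cc2ccccc2)CO1
Why: N-acylation by anhydride ring-opening; the lithiated oxazolidinone attacks the unconjugated, less hindered CH2–C=O carbonyl, as amines and alcohols do, leaving the acrylic acid free.

**Step 5**
Reactants: 6, itaconyl imide acid
Product: 7, methyl (S)-4-(4-benzyl-2-oxooxazolidin-3-yl)-2-methylene-4-oxobutanoate
Conditions: MeI, KHCO3, DMF, rt
Reagents that add atoms: iodomethane, CI
Why: Carboxylate O-alkylation under a base too weak to enolise the imide or isomerise the exo-methylene.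

**Step 6**
Reactants: 4, aryl bromide; 7, itaconyl imide ester
Product: 8, methyl (E)-2-{2-[(S)-4-benzyl-2-oxooxazolidin-3-yl]-2-oxoethyl}-3-[3-methoxy-4-(triisopropylsilyloxy)phenyl]acrylate
Conditions: Pd2(dba)3 (2 mol %), [HP(t-Bu)3]BF4 (8 mol %), Cy2NMe, dioxane, 50–70 °C
Reagents that add atoms: none
Why: Mizoroki–Heck arylation of the 1,1-disubstituted acrylate; syn β-H elimination of the benzylic hydrogen gives the aryl-conjugated E-alkene (aryl trans to CO2Me, cis to the CH2C(O)N arm), the geometry needed for ring closure.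

**Step 7**
Reactants: 9, p-cresol
Product: 10, 4-hydroxybenzaldehyde
Conditions: CoCl2·6H2O (2 mol %), NaOH (3 equiv), MeOH, O2 (1 atm), 60 °C; then H3O+
Reagents that add atoms: dioxygen, O=O
Why: Base-promoted Co-catalysed benzylic autoxidation via the p-quinone methide; it stops at the aldehyde because the phenoxide deactivates it towards further oxidation.

**Step 8**
Reactants: 10, 4-hydroxybenzaldehyde
Product: 11, 3-bromo-4-hydroxybenzaldehyde
Conditions: Br2 (1.0 equiv), CHCl3, 0 °C
Reagents that add atoms: bromine, BrBr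
Why: Electrophilic aromatic bromination ortho to OH (para is blocked, and CHO directs meta to the same carbon).

**Step 9**
Reactants: 11, 3-bromo-4-hydroxybenzaldehyde
Product: 12, vanillin (4-hydroxy-3-methoxybenzaldehyde)
Conditions: NaOMe (4 equiv), CuBr (10 mol %), DMF–MeOH, 110 °C; then H3O+
Reagents that add atoms: sodium methoxide, [Na+].[O-]C
Why: Ullmann-type Cu-catalysed methoxylation of the aryl bromide, assisted by the ortho phenoxide.

**Step 10**
Reactants: 12, vanillin
Product: 13, 3-methoxy-4-(triisopropylsilyloxy)benzaldehyde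
Conditions: TIPSCl, imidazole, DMF, rt
Reagents that add atoms: chlorotriisopropylsilane, CC(C)[Si](Cl)(C(C)C)C(C)C
Why: Phenol silylation; the silyloxy group remains a strong para donor for the later benzylic cation.

**Step 11**
Reactants: 8, imide; 13, aldehyde
Product: 14, methyl (E,3S,4S)-3-[(S)-4-benzyl-2-oxooxazolidine-3-carbonyl]-4-hydroxy-4-[3-methoxy-4-(triisopropylsilyloxy)phenyl]-2-[3-methoxy-4-(triisopropylsilyloxy)benzylidene]butanoate (syn aldol)
Conditions: 8, n-Bu2BOTf (1.2 equiv), i-Pr2NEt (1.4 equiv), CH2Cl2, −78 → 0 °C; then 13, −78 → −10 °C; pH 7 buffer, MeOH, H2O2, 0 °C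
Reagents that add atoms: none
Why: Evans syn-aldol: the Z(O)-boron dienolate reacts at its α-carbon through a Zimmerman–Traxler chair on the face opposite the benzyl group of the (S)-auxiliary, fixing the future C2 (the (S)-carbinol centre is lost in step 12).

**Step 12**
Reactants: 14, syn-aldol adduct
Product: 15, methyl (1S,2R)-2-[(S)-4-benzyl-2-oxooxazolidine-3-carbonyl]-6-methoxy-1-[3-methoxy-4-(triisopropylsilyloxy)phenyl]-7-(triisopropylsilyloxy)-1,2-dihydronaphthalene-3-carboxylate (trans; target locants)
Conditions: TFA (10 equiv), CH2Cl2, −20 → 0 °C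
Reagents that add atoms: none
Why: SN1 ionisation to the p-silyloxybenzyl cation and intramolecular Friedel–Crafts alkylation by the arene carbon para to OMe; attack anti to the C2 acyl group gives the trans (also thermodynamic) C1 configuration, with C2 untouched.

**Step 13**
Reactants: 15, dihydronaphthalene ester imide
Product: 16, [(1S,2R)-6-methoxy-1-[3-methoxy-4-(triisopropylsilyloxy)phenyl]-7-(triisopropylsilyloxy)-1,2-dihydronaphthalene-2,3-diyl]dimethanol
Conditions: LiAlH4 (3 equiv), THF, −20 → 0 °C; Rochelle salt work-up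
Reagents that add atoms: none
Why: Hydride reduction cleaves the N-acyl oxazolidinone to CH2OH (auxiliary released) and reduces the enoate 1,2 to the allylic alcohol at low temperature; no stereocentre is enolisable afterwards.

**Step 14**
Reactants: 16, bis-TIPS diol
Product: 17, (1S,2R)-1-(4-hydroxy-3-methoxyphenyl)-2,3-bis(hydroxymethyl)-6-methoxy-1,2-dihydronaphthalen-7-ol, i.e. (7R,8S)-8-(4-hydroxy-3-methoxyphenyl)-6,7-bis(hydroxymethyl)-3-methoxy-7,8-dihydronaphthalen-2-ol (target)
Conditions: TBAF (2.5 equiv), AcOH (2.5 equiv), THF, 0 °C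
Reagents that add atoms: none
Why: Fluoride cleavage of both aryl Si–O bonds; AcOH buffering avoids phenoxide/quinone-methide chemistry of the cinnamyl-type alcohol.

## Compound list

1 | catechol | Oc1ccccc1O | starting material
2 | 2-methoxyphenol | COc1ccccc1O | intermediate
3 | 4-bromo-2-methoxyphenol | COc1cc(Br)ccc1O | intermediate
4 | (4-bromo-2-methoxyphenoxy)triisopropylsilane | COc1cc(Br)ccc1O[Si](C(C)C)(C(C)C)C(C)C | intermediate
5 | itaconic anhydride | C=C1CC(=O)OC1=O | starting material
6 | (S)-4-(4-benzyl-2-oxooxazolidin-3-yl)-2-methylene-4-oxobutanoic acid | C=C(CC(=O)N1[C@@H](Cc2ccccc2)COC1=O)C(=O)O | intermediate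
7 | methyl (S)-4-(4-benzyl-2-oxooxazolidin-3-yl)-2-methylene-4-oxobutanoate | C=C(CC(=O)N1[C@@H](Cc2ccccc2)COC1=O)C(=O)OC | intermediate
8 | methyl (E)-2-{2-[(S)-4-benzyl-2-oxooxazolidin-3-yl]-2-oxoethyl}-3-[3-methoxy-4-(TIPSO)phenyl]acrylate | COC(=O)/C(CC(=O)N1[C@@H](Cc2ccccc2)COC1=O)=C/c3ccc(O[Si](C(C)C)(C(C)C)C(C)C)c(OC)c3 | intermediate
9 | p-cresol | Cc1ccc(O)cc1 | starting material
10 | 4-hydroxybenzaldehyde | O=Cc1ccc(O)cc1 | intermediate
11 | 3-bromo-4-hydroxybenzaldehyde | O=Cc1ccc(O)c(Br)c1 | intermediate
12 | vanillin | COc1cc(C=O)ccc1O | intermediate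
13 | 3-methoxy-4-(triisopropylsilyloxy)benzaldehyde | COc1cc(C=O)ccc1O[Si](C(C)C)(C(C)C)C(C)C | intermediate
14 | syn-aldol adduct, (E,3S,4S), (S)-auxiliary | COC(=O)/C(=C/c1ccc(O[Si](C(C)C)(C(C)C)C(C)C)c(OC)c1)[C@H](C(=O)N2[C@@H](Cc3ccccc3)COC2=O)[C@H](O)c4ccc(O[Si](C(C)C)(C(C)C)C(C)C)c(OC)c4 | intermediate
15 | trans-(1S,2R) dihydronaphthalene ester imide, bis-TIPS | COc1cc([C@H]2c3cc(O[Si](C(C)C)(C(C)C)C(C)C)c(OC)cc3C=C(C(=O)OC)[C@@H]2C(=O)N4[C@@H](Cc5ccccc5)COC4=O)ccc1O[Si](C(C)C)(C(C)C)C(C)C | intermediate
16 | (1S,2R) bis-TIPS diol | COc1cc([C@H]2c3cc(O[Si](C(C)C)(C(C)C)C(C)C)c(OC)cc3C=C(CO)[C@@H]2CO)ccc1O[Si](C(C)C)(C(C)C)C(C)C | intermediate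
17 | (1S,2R)-1-(4-hydroxy-3-methoxyphenyl)-2,3-bis(hydroxymethyl)-6-methoxy-1,2-dihydronaphthalen-7-ol | COc1cc([C@H]2c3cc(O)c(OC)cc3C=C(CO)[C@@H]2CO)ccc1O | target

## Summary

Total step count: 14.

Longest linear sequence: 8 steps (catechol arm: steps 1, 2, 3, 6, 11, 12, 13, 14; the p-cresol arm, steps 7–14, is also 8; the itaconic arm is 7).

Three steps most likely to fail:

- **Step 6 (Heck; also covers the regiochemistry and isomerisation risk of step 4).** β-H elimination toward the CH2C(O)N arm, or itaconate → mesaconate/citraconate isomerisation, could erode yield. Fallback: drop the Heck/itaconate arm and build the same skeleton by Stobbe condensation of a base-stable ether of vanillin 12 with dimethyl succinate (from succinic anhydride/MeOH) to the (E)-half-ester, then PivCl/Et3N and the lithiated auxiliary.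
- **Step 11 (aldol).** The hindered, cross-conjugated boron enolate and an electron-rich aldehyde may give low conversion or retro-aldol. Fallback: acylation–reduction. Acylate the chelated Na enolate of the imide with the acid chloride of TIPS-vanillic acid, then reduce the ketone to the benzylic alcohol (its configuration is irrelevant, as it is ionised in step 12). This needs the enantiomeric (R)-auxiliary, because chelated-enolate acylation has the opposite facial sense.
- **Step 12 (Friedel–Crafts closure).** E1 loss of the activated C2–H to a bis-arylidene, or C2 epimerisation, would destroy the stereocentre. Fallback: remove the auxiliary first (LiBH4) so C2 is no longer α to a carbonyl, cyclise the resulting α-arylidene-γ-butyrolactone with TFA, then open the lactone with LiAlH4 to the same diol 16.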